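## Retrosynthetic overview

1. C6–O last: the 6α-hydroxyl and the C5=C10 alkene arise together from a singlet-oxygen ene reaction on a C5=C6 alkene that carries an axial 10α-H; aryl acetate removal then gives the target.
2. C19–O before that: the phloretate ester is installed by acyloxylation of the equatorial 4β-methyl C–H of a 4,4-dimethyl-3-ketone with O-acetylphloretic acid, which sets C4.
3. Butenolide: attached as a whole ring by hydroboration of a C9 vinyl group and Suzuki coupling with 4-bromofuran-2(5H)-one.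
4. Ring A: Robinson annulation (ethyl vinyl ketone) on the C10 enolate of ring B, then deconjugative C4 methylation.
5. Ring order: ring B first ((S)-3,4-dimethylcyclohex-2-enone from 3,4-dimethylanisole; a vinyl cuprate sets C9), then ring A, then the pre-formed butenolide.

Numbering and assumption: positions follow halimane numbering (ring A = C1–C5 and C10, ring B = C5–C10, C19 = the oxygenated carbon on C4) and β is the face of the C8 and C9 methyls; the quinine-derived amine of step 2 is assumed to be the pseudoenantiomer that gives the S enone (otherwise the quinidine-derived one is used).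

## Route

Step 1
Reactants: 1 4-methoxy-1,2-dimethylbenzene (3,4-dimethylanisole)
Product: 3 3,4-dimethylcyclohex-3-en-1-one, via Birch diene 2 (not isolated)
Conditions: Li, liq. NH3, THF, t-BuOH, −78 to −33 °C; then (CO2H)2 (cat.), MeOH/H2O, rt
Reagents that add atoms: water, O
Why: Birch reduction leaves the methoxy- and methyl-bearing carbons on the two double bonds, and mild enol ether hydrolysis gives the β,γ-unsaturated ketone without moving the tetrasubstituted alkene into conjugation.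

Step 2
Reactants: 3 3,4-dimethylcyclohex-3-en-1-one
Product: 4 (4S)-3,4-dimethylcyclohex-2-en-1-one
Conditions: 9-amino-9-deoxy-epi-quinine (C20H25N3O, 10 mol%), PhCO2H (20 mol%), toluene, −20 °C
Reagents that add atoms: none
Why: Asymmetric proton-transfer isomerisation through a chiral dienamine, in which the amine catalyst delivers the proton to one face of C4 of the enone (future C8) and so sets it as S.

Step 3
Reactants: 4 (4S)-3,4-dimethylcyclohex-2-en-1-one
Product: 5 {[(3R,4S)-3-ethenyl-3,4-dimethylcyclohex-1-en-1-yl]oxy}trimethylsilane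
Conditions: CH2=CHMgBr, CuBr·SMe2 (10 mol%), Me3SiCl, THF, −78 °C; Et3N quench
Reagents that add atoms: vinylmagnesium bromide, C=C[Mg]Br; chlorotrimethylsilane, C[Si](C)(C)Cl
Why: Copper-catalysed conjugate addition in which the vinyl group enters anti to the ring methyl, creating the quaternary centre (future C9, the two methyls cis) while Me3SiCl traps the enolate regiospecifically at the future C10.

Step 4
Reactants: 5 {[(3R,4S)-3-ethenyl-3,4-dimethylcyclohex-1-en-1-yl]oxy}trimethylsilane; 6 pent-1-en-3-one (ethyl vinyl ketone)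
Product: 8 (4aS,5R,6S)-5-ethenyl-1,5,6-trimethyl-4,4a,5,6,7,8-hexahydronaphthalen-2(3H)-one, via diketone 7 (not isolated)
Conditions: BF3·OEt2, i-PrOH, CH2Cl2, −78 °C; then NaOMe, MeOH, 65 °C
Reagents that add atoms: none
Why: Robinson annulation run as a Mukaiyama–Michael addition at the enol ether carbon followed by base aldol condensation, the epimerisable C10 settling under NaOMe with C1 equatorial on ring B (10α-H, cis to the C9 side chain).

Step 5
Reactants: 8 (4aS,5R,6S)-5-ethenyl-1,5,6-trimethyl-4,4a,5,6,7,8-hexahydronaphthalen-2(3H)-one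
Product: 9 (4aS,5R,6S)-5-ethenyl-1,1,5,6-tetramethyl-3,4,4a,5,6,7-hexahydronaphthalen-2(1H)-one
Conditions: KOtBu (1.3 equiv), MeI (3 equiv), t-BuOH/THF, 0 °C to rt
Reagents that add atoms: iodomethane, CI
Why: Deconjugative α-alkylation of the extended dienolate places the second methyl on C4 and moves the alkene to C5=C6 without touching the 10α-H.

Step 6
Reactants: 9 (4aS,5R,6S)-5-ethenyl-1,1,5,6-tetramethyl-3,4,4a,5,6,7-hexahydronaphthalen-2(1H)-one; 10 4-bromofuran-2(5H)-one
Product: 12 4-{2-[(1R,2S,8aS)-1,2,5,5-tetramethyl-6-oxo-1,2,3,5,6,7,8,8a-octahydronaphthalen-1-yl]ethyl}furan-2(5H)-one, via alkylborane 11 (not isolated)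
Conditions: 9-borabicyclo[3.3.1]nonane dimer, THF, rt; then 10, PdCl2(dppf) (5 mol%), AsPh3, aq. K3PO4, DMF, rt
Reagents that add atoms: none
Why: Anti-Markovnikov hydroboration of the terminal vinyl group by the hindered borane (the trisubstituted alkene and the neopentyl ketone react far more slowly) followed by B-alkyl Suzuki–Miyaura coupling with the vinyl bromide of the butenolide.

Step 7
Reactants: 13 3-(4-hydroxyphenyl)propanoic acid (phloretic acid)
Product: 14 3-[4-(acetyloxy)phenyl]propanoic acid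
Conditions: Ac2O, pyridine, rt; then H2O
Reagents that add atoms: acetic anhydride, CC(=O)OC(C)=O
Why: O-acetylation of the phenol, needed because a free phenol would not survive the oxidant of step 8 or singlet oxygen in step 9, the mixed anhydride at the acid being hydrolysed on aqueous work-up.

Step 8
Reactants: 12 4-{2-[(1R,2S,8aS)-1,2,5,5-tetramethyl-6-oxo-1,2,3,5,6,7,8,8a-octahydronaphthalen-1-yl]ethyl}furan-2(5H)-one; 14 3-[4-(acetyloxy)phenyl]propanoic acid
Product: 15 {(1S,4aS,5R,6S)-1,5,6-trimethyl-2-oxo-5-[2-(5-oxo-2,5-dihydrofuran-3-yl)ethyl]-1,2,3,4,4a,5,6,7-octahydronaphthalen-1-yl}methyl 3-[4-(acetyloxy)phenyl]propanoate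
Conditions: 14 (3 equiv), Pd(OCOCF3)2 (10 mol%), glycine (40 mol%), 1-fluoro-2,4,6-trimethylpyridinium tetrafluoroborate (1.5 equiv), (CF3)2CHOH, 90 °C
Reagents that add atoms: none
Why: Proposed new method: the C3 ketone condenses reversibly with glycine to an imine whose N,O-chelate holds divalent palladium beside the equatorial 4β-methyl (the ring A chair fixed by the axial 10α-H makes the 4α-methyl axial and out of reach), carboxylate-assisted C–H cleavage gives a five-membered palladacycle, the N-fluoropyridinium salt oxidises it to tetravalent palladium, and C–O reductive elimination with the carboxylate of 14 forms the C19–O ester bond and sets C4 as S before imine hydrolysis returns the ketone and glycine, the closest known chemistry being oxime-directed palladium-catalysed acetoxylation of the β-methyl groups of ketoximes with PhI(OAc)2 and transient-imine-directed C(sp3)–H arylation of ketones.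

Step 9
Reactants: 15 {(1S,4aS,5R,6S)-1,5,6-trimethyl-2-oxo-5-[2-(5-oxo-2,5-dihydrofuran-3-yl)ethyl]-1,2,3,4,4a,5,6,7-octahydronaphthalen-1-yl}methyl 3-[4-(acetyloxy)phenyl]propanoate
Product: 17 {(1S,5R,6S,8S)-8-hydroxy-1,5,6-trimethyl-2-oxo-5-[2-(5-oxo-2,5-dihydrofuran-3-yl)ethyl]-1,2,3,4,5,6,7,8-octahydronaphthalen-1-yl}methyl 3-[4-(acetyloxy)phenyl]propanoate, via hydroperoxide 16 (not isolated)
Conditions: O2, hν (white LED), 5,10,15,20-tetraphenylporphyrin (1 mol%), CH2Cl2, −20 °C, stopped when 15 is consumed; then PPh3, 0 °C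
Reagents that add atoms: dioxygen, O=O
Why: Schenck ene reaction in which singlet oxygen bonds to C6 on the α face while taking the axial allylic 10α-H (geminal to the bulky C4 group), which shifts the alkene to C5=C10 and sets C6 as S, followed by reduction of the hydroperoxide by PPh3.

Step 10
Reactants: 17 {(1S,5R,6S,8S)-8-hydroxy-1,5,6-trimethyl-2-oxo-5-[2-(5-oxo-2,5-dihydrofuran-3-yl)ethyl]-1,2,3,4,5,6,7,8-octahydronaphthalen-1-yl}methyl 3-[4-(acetyloxy)phenyl]propanoate
Product: 18 {(1S,5R,6S,8S)-8-hydroxy-1,5,6-trimethyl-2-oxo-5-[2-(5-oxo-2,5-dihydrofuran-3-yl)ethyl]-1,2,3,4,5,6,7,8-octahydronaphthalen-1-yl}methyl 3-(4-hydroxyphenyl)propanoate (CNP0301014.1)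
Conditions: NH4OAc (8 equiv), MeOH/H2O 4:1, rt
Reagents that add atoms: none
Why: Chemoselective solvolysis of the aryl acetate, which is far more electrophilic than the neopentyl alkyl ester and the butenolide.

## Compound list

1 | 4-methoxy-1,2-dimethylbenzene (3,4-dimethylanisole) | COc1ccc(C)c(C)c1 | starting material
2 | 1-methoxy-4,5-dimethylcyclohexa-1,4-diene (not isolated) | COC1=CCC(C)=C(C)C1 | intermediate
3 | 3,4-dimethylcyclohex-3-en-1-one | CC1=C(C)CC(=O)CC1 | intermediate
4 | (4S)-3,4-dimethylcyclohex-2-en-1-one | C[C@H]1CCC(=O)C=C1C | intermediate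
5 | {[(3R,4S)-3-ethenyl-3,4-dimethylcyclohex-1-en-1-yl]oxy}trimethylsilane (vinyl trans to the neighbouring methyl) | C[C@H]1CCC(O[Si](C)(C)C)=C[C@]1(C)C=C | intermediate
6 | pent-1-en-3-one (ethyl vinyl ketone) | C=CC(=O)CC | starting material
7 | (2S,3R,4S)-3-ethenyl-3,4-dimethyl-2-(3-oxopentyl)cyclohexan-1-one (not isolated) | C[C@H]1CCC(=O)[C@@H](CCC(=O)CC)[C@]1(C)C=C | intermediate
8 | (4aS,5R,6S)-5-ethenyl-1,5,6-trimethyl-4,4a,5,6,7,8-hexahydronaphthalen-2(3H)-one (10α-H, 8β-Me, 9β-Me, 9α-vinyl) | C[C@H]1CCC2=C(C)C(=O)CC[C@H]2[C@]1(C)C=C | intermediate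
9 | (4aS,5R,6S)-5-ethenyl-1,1,5,6-tetramethyl-3,4,4a,5,6,7-hexahydronaphthalen-2(1H)-one (C5=C6 alkene, 10α-H) | C[C@H]1CC=C2C(C)(C)C(=O)CC[C@H]2[C@]1(C)C=C | intermediate
10 | 4-bromofuran-2(5H)-one | BrC1=CC(=O)OC1 | starting material
11 | 9-{2-[(1R,2S,8aS)-1,2,5,5-tetramethyl-6-oxo-1,2,3,5,6,7,8,8a-octahydronaphthalen-1-yl]ethyl}-9-borabicyclo[3.3.1]nonane (not isolated) | C[C@H]1CC=C2C(C)(C)C(=O)CC[C@H]2[C@]1(C)CCB1C2CCCC1CCC2 | intermediate
12 | 4-{2-[(1R,2S,8aS)-1,2,5,5-tetramethyl-6-oxo-1,2,3,5,6,7,8,8a-octahydronaphthalen-1-yl]ethyl}furan-2(5H)-one | C[C@H]1CC=C2C(C)(C)C(=O)CC[C@H]2[C@]1(C)CCC1=CC(=O)OC1 | intermediate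
13 | 3-(4-hydroxyphenyl)propanoic acid (phloretic acid) | OC(=O)CCc1ccc(O)cc1 | starting material
14 | 3-[4-(acetyloxy)phenyl]propanoic acid | CC(=O)Oc1ccc(CCC(=O)O)cc1 | intermediate
15 | {(1S,4aS,5R,6S)-1,5,6-trimethyl-2-oxo-5-[2-(5-oxo-2,5-dihydrofuran-3-yl)ethyl]-1,2,3,4,4a,5,6,7-octahydronaphthalen-1-yl}methyl 3-[4-(acetyloxy)phenyl]propanoate (4β-CH2O, 4α-Me, 10α-H) | C[C@H]1CC=C2[C@@](C)(COC(=O)CCc3ccc(OC(C)=O)cc3)C(=O)CC[C@H]2[C@]1(C)CCC1=CC(=O)OC1 | intermediate
16 | {(1S,5R,6S,8S)-8-hydroperoxy-1,5,6-trimethyl-2-oxo-5-[2-(5-oxo-2,5-dihydrofuran-3-yl)ethyl]-1,2,3,4,5,6,7,8-octahydronaphthalen-1-yl}methyl 3-[4-(acetyloxy)phenyl]propanoate (6α-OOH, not isolated) | C[C@H]1C[C@H](OO)C2=C(CCC(=O)[C@]2(C)COC(=O)CCc2ccc(OC(C)=O)cc2)[C@]1(C)CCC1=CC(=O)OC1 | intermediate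
17 | {(1S,5R,6S,8S)-8-hydroxy-1,5,6-trimethyl-2-oxo-5-[2-(5-oxo-2,5-dihydrofuran-3-yl)ethyl]-1,2,3,4,5,6,7,8-octahydronaphthalen-1-yl}methyl 3-[4-(acetyloxy)phenyl]propanoate (6α-OH) | C[C@H]1C[C@H](O)C2=C(CCC(=O)[C@]2(C)COC(=O)CCc2ccc(OC(C)=O)cc2)[C@]1(C)CCC1=CC(=O)OC1 | intermediate
18 | {(1S,5R,6S,8S)-8-hydroxy-1,5,6-trimethyl-2-oxo-5-[2-(5-oxo-2,5-dihydrofuran-3-yl)ethyl]-1,2,3,4,5,6,7,8-octahydronaphthalen-1-yl}methyl 3-(4-hydroxyphenyl)propanoate (halimane numbering 4S,6S,8S,9R) | C[C@H]1C[C@H](O)C2=C(CCC(=O)[C@]2(C)COC(=O)CCc2ccc(O)cc2)[C@]1(C)CCC1=CC(=O)OC1 | target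

## Step count and risks

Total step count: 10. Longest linear sequence: 9 steps (steps 1–6, 8, 9 and 10; step 7 is a one-step side branch).

Steps most likely to fail:

**Step 4 (annulation).** The Michael addition has to take place at a neopentyl carbon next to the quaternary C9, and ethyl vinyl ketone can polymerise under BF3·OEt2. Fallback from 5 back to 9: MeLi in THF at 0 °C cleaves the silyl ether to the lithium enolate F1. Addition of F1 to 3-(trimethylsilyl)but-3-en-2-one (anionic Stork–Ganem Michael addition, where the silyl group stabilises the adduct and suppresses polymerisation) gives the silyl diketone F2. KOH in MeOH at reflux removes silicon, closes ring A and equilibrates C10 to give the C4-unsubstituted enone F3. Exhaustive deconjugative methylation (KOtBu, excess MeI) then installs both C4 methyls and rejoins the route at 9.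

**Step 8 (the proposed new step).** Imine formation at the hindered ketone may be slow, the enamine tautomer may be fluorinated at C2, and C–F rather than C–O reductive elimination may compete. Fallback by known chemistry from 12 back to 15: NH2OH·HCl and NaOAc in EtOH give the E-oxime F4. Ac2O/AcOH converts it in the flask to the O-acetyl oxime F5, and Pd(OAc)2 (5 mol%) with PhI(OAc)2 at 100 °C then acetoxylates the equatorial 4β-methyl to give the acetoxylated O-acetyl oxime F6. K2CO3 in MeOH removes both acetyl groups to give the hydroxy oxime F7. TiCl3 with NH4OAc in aqueous dioxane cleaves the oxime to the 19-hydroxy ketone F8. Esterification of F8 with 14 (EDC·HCl, DMAP, CH2Cl2) gives 15.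

**Step 9 (ene reaction).** Singlet oxygen could instead bond to C5 and take a C7 hydrogen, and the tetrasubstituted alkene of the product could be oxidised further. Fallback from 15 back to 17: dimethyldioxirane in acetone at 0 °C epoxidises the C5=C6 alkene from the α face (the β face is shielded by the axial C9 methyl) to give the 5α,6α-epoxide F9. Me3SiOTf with 2,6-lutidine at −78 °C and then DBU opens the epoxide at the tertiary C5 with loss of the C10 hydrogen, giving the 6α-trimethylsilyl ether F10 with the C5=C10 alkene. Dilute citric acid in MeOH removes silicon and gives 17.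

## Further compounds

F1 | step 4 | lithium (3R,4S)-3-ethenyl-3,4-dimethylcyclohex-1-en-1-olate | C[C@H]1CCC([O-])=C[C@]1(C)C=C.[Li+]
F2 | step 4 | (2S,3R,4S)-3-ethenyl-3,4-dimethyl-2-[3-oxo-2-(trimethylsilyl)butyl]cyclohexan-1-one (mixture at the silyl-bearing carbon) | C[C@H]1CCC(=O)[C@@H](CC([Si](C)(C)C)C(C)=O)[C@]1(C)C=C
F3 | step 4 | (4aR,5R,6S)-5-ethenyl-5,6-dimethyl-4,4a,5,6,7,8-hexahydronaphthalen-2(3H)-one (10α-H) | C[C@H]1CCC2=CC(=O)CC[C@H]2[C@]1(C)C=C
F4 | step 8 | E-oxime of 12 at C3 | C[C@H]1CC=C2C(C)(C)/C(=N/O)CC[C@H]2[C@]1(C)CCC1=CC(=O)OC1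
F5 | step 8 | O-acetyl E-oxime of 12 | C[C@H]1CC=C2C(C)(C)/C(=N/OC(C)=O)CC[C@H]2[C@]1(C)CCC1=CC(=O)OC1
F6 | step 8 | O-acetyl E-oxime of 12 carrying a 4β-acetoxymethyl group (4α-methyl) | C[C@H]1CC=C2[C@@](C)(COC(C)=O)/C(=N/OC(C)=O)CC[C@H]2[C@]1(C)CCC1=CC(=O)OC1
F7 | step 8 | E-oxime of 12 carrying a 4β-hydroxymethyl group (4α-methyl) | C[C@H]1CC=C2[C@@](C)(CO)/C(=N/O)CC[C@H]2[C@]1(C)CCC1=CC(=O)OC1
F8 | step 8 | 4-{2-[(1R,2S,5S,8aS)-5-(hydroxymethyl)-1,2,5-trimethyl-6-oxo-1,2,3,5,6,7,8,8a-octahydronaphthalen-1-yl]ethyl}furan-2(5H)-one | C[C@H]1CC=C2[C@@](C)(CO)C(=O)CC[C@H]2[C@]1(C)CCC1=CC(=O)OC1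
F9 | step 9 | 5α,6α-epoxide of 15 | C[C@H]1C[C@@H]2O[C@@]23[C@@](C)(COC(=O)CCc4ccc(OC(C)=O)cc4)C(=O)CC[C@H]3[C@]1(C)CCC1=CC(=O)OC1
F10 | step 9 | 6α-O-trimethylsilyl ether of 17 | C[C@H]1C[C@H](O[Si](C)(C)C)C2=C(CCC(=O)[C@]2(C)COC(=O)CCc2ccc(OC(C)=O)cc2)[C@]1(C)CCC1=CC(=O)OC1
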